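**Plan**

- Numbering used throughout: seven-membered ring C1 (angular CMe), C5 (fusion CH), C6 (CH–O‑vanilloyl), C7, C8 (C(OH)Me), C9, C10; five-membered ring C1, C2=C3, C4 (C(OH)iPr), C5.
- Retrosynthetic cuts, in order: the C6 ester; C4–isopropyl; C2=C3 (metathesis); C4–C5 (aldol); C1–C2 (conjugate addition); last, C1–C5 and C7–C8 of the seven-membered ring.
- Enabling feature: in the seven-membered ring, C5–C6(O)–C7 is an acetone unit spanning C1 and C8, two methyl-bearing carbons linked through C9–C10, with oxygen on C8. This is the pattern of 2,5-dimethylfuran, so the carbocycle is an oxyallyl/furan (4+3) adduct whose oxygen bridge is later cut to leave the C8 carbinol.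
- Forward order: seven-membered ring first (as an 8-oxabicyclo[3.2.1]octenone), hydrogenation, desymmetrising bridge opening to the C5=C1 enone, vinyl at C1, acrolein at C5, C6 reduction, five-membered ring by metathesis, C4 oxidation, isopropyl addition, vanilloylation.
- Stereochemistry: C8 (absolute) from chiral lithium amide desymmetrisation of the meso adduct; C1 and C5 from the C8-biased chair of the seven-membered ring; C6 relayed from the temporary C4 carbinol by chelate reduction; C4 from attack anti to the angular methyl.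

Key step: step 1

Assumption: the (S,S)-amide is taken to remove the proton next to the (S)-bridgehead of 5; if the sense proves opposite, the (R,R)-amide is used with no other change.

**Route**

Step 1
Reactants: 1 2,5-dimethylfuran; 2 1,1,3,3-tetrabromoacetone
Product: 4 meso-(1R,5S)-1,5-dimethyl-8-oxabicyclo[3.2.1]oct-6-en-3-one, via 2,4-dibromo cycloadduct 3 (not isolated)
Conditions: Zn–Cu couple, THF, −10 °C → rt (1 in excess); then Zn–Cu couple, NH4Cl, MeOH, rt
Reagents that add atoms: none
Why: Zinc strips two bromines from 2 to give a zinc-bound 1,3-dibromo-2-oxyallyl cation, a three-carbon 2π partner that adds across C2 and C5 of the furan diene (concerted, or stepwise through a furan-stabilised oxocarbenium ion), and the two remaining bromines are then removed reductively. The closest known reaction type is the zinc/polybromoketone oxyallyl cation–furan (4+3) cycloaddition. The seven-membered carbocycle is closed by the cycloaddition itself, forming C1–C5 and C7–C8 at once, while the furan oxygen stays as a temporary C1–O–C8 bridge. The two bridgehead stereocentres are fixed by the bridge, which forces both methyls cis across it, so only the meso adduct can form and the transient CHBr centres are erased. The selectivity needed is periselectivity for (4+3) addition over electrophilic substitution of the furan, secured by the methyl groups that block C2 and C5 and raise the diene HOMO.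

Step 2
Reactants: 4 meso-(1R,5S)-1,5-dimethyl-8-oxabicyclo[3.2.1]oct-6-en-3-one
Product: 5 meso-(1R,5S)-1,5-dimethyl-8-oxabicyclo[3.2.1]octan-3-one
Conditions: H2 (1 atm), 10% Pd/C, EtOAc, rt
Reagents that add atoms: none
Why: Heterogeneous catalytic hydrogenation saturates the strained cis-alkene and leaves the ketone alone, giving the C9–C10 ethano unit without disturbing the meso symmetry.

Step 3
Reactants: 5 meso-(1R,5S)-1,5-dimethyl-8-oxabicyclo[3.2.1]octan-3-one
Product: 7 (1S,5R)-1,5-dimethyl-3-(triethylsilyloxy)-8-oxabicyclo[3.2.1]oct-2-ene, via lithium enolate 6 (not isolated)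
Conditions: lithium (S,S)-bis(1-phenylethyl)amide·LiCl [from the amine hydrochloride, n-BuLi (2 equiv)], TESCl present (internal quench), THF, −100 → −78 °C, slow addition of 5; Et3N, aq. NaHCO3
Reagents that add atoms: chlorotriethylsilane, CC[Si](Cl)(CC)CC
Why: Enantiotopos-selective deprotonation of a meso ketone by a C2-symmetric chiral lithium amide (chiral-base desymmetrisation with internal silyl quench) removes the proton next to the (S)-bridgehead, which decides that this bridgehead becomes sp2 C1 and that the (R)-bridgehead survives as the C8 carbinol centre.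

Step 4
Reactants: 7 (1S,5R)-1,5-dimethyl-3-(triethylsilyloxy)-8-oxabicyclo[3.2.1]oct-2-ene
Product: 8 (6R)-3,6-dimethyl-6-(triethylsilyloxy)cyclohept-2-en-1-one
Conditions: TESOTf (5 mol%), CH2Cl2, −78 → −20 °C; Et3N quench
Reagents that add atoms: none
Why: Silyl-triflate-catalysed vinylogous ring opening, in which silylation of the bridge oxygen lets the enol ether expel the tertiary C1–O bond and the resulting O-silyl enone cation hands its silyl group to the next molecule, cuts the same bond as a base-mediated E1cB opening but delivers the C8 oxygen as a silyl ether that cannot undergo retro-aldol cleavage, and it does not touch the C8 stereocentre.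

Step 5
Reactants: 8 (6R)-3,6-dimethyl-6-(triethylsilyloxy)cyclohept-2-en-1-one
Product: 9 (3S,6R)-3-ethenyl-3,6-dimethyl-6-(triethylsilyloxy)-1-(trimethylsilyloxy)cyclohept-1-ene
Conditions: vinylMgBr, CuBr·SMe2 (10 mol%), TMSCl, HMPA, THF, −78 °C; Et3N, cold aq. NaHCO3
Reagents that add atoms: vinylmagnesium bromide, C=C[Mg]Br; chlorotrimethylsilane, C[Si](C)(C)Cl
Why: Copper-catalysed, TMSCl-accelerated conjugate addition of a Grignard reagent builds the quaternary C1 and traps the enolate regiospecifically as the C5=C6 enol silane; in the chair-like transition state the vinyl group enters axially on the face away from the ring body, and since the C8 silyloxy group prefers the axial site over methyl, vinyl is expected trans to OSiEt3.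

Step 6
Reactants: 9 (3S,6R)-3-ethenyl-3,6-dimethyl-6-(triethylsilyloxy)-1-(trimethylsilyloxy)cyclohept-1-ene; 10 acrolein
Product: 13 (2R,3S,6R)-3-ethenyl-2-[(1R)-1-hydroxyprop-2-en-1-yl]-3,6-dimethyl-6-(triethylsilyloxy)cycloheptan-1-one, via lithium enolate 11 (not isolated), via dicyclohexylboron enolate 12 (not isolated)
Conditions: MeLi, THF, 0 °C; Cy2BCl, −78 °C; acrolein, −78 → −20 °C; pH 7 buffer, MeOH, H2O2, 0 °C
Reagents that add atoms: none
Why: The enol silane is cleaved to the regiodefined lithium enolate, exchanged to the boron (E)-enolate and joined to acrolein in a boron aldol reaction through a Zimmerman–Traxler chair, which gives the anti C4/C5 relationship, while the aldehyde is expected to approach C5 anti to the pseudoaxial C1 vinyl group so that the new side chain lies trans to vinyl.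

Step 7
Reactants: 13 (2R,3S,6R)-3-ethenyl-2-[(1R)-1-hydroxyprop-2-en-1-yl]-3,6-dimethyl-6-(triethylsilyloxy)cycloheptan-1-one
Product: 15 (1S,2S,3S,6R)-3-ethenyl-2-[(1R)-1-hydroxyprop-2-en-1-yl]-3,6-dimethyl-6-(triethylsilyloxy)cycloheptan-1-ol, via diethylboron chelate 14 (not isolated)
Conditions: Et2BOMe, THF–MeOH (4:1), −78 °C; NaBH4, −78 °C; AcOH, then MeOH co-evaporation
Reagents that add atoms: none
Why: In this Narasaka–Prasad reduction external hydride attacks the boron chelate of the β-hydroxy ketone to give the 1,3-syn diol, which together with the anti aldol places the C6 hydroxyl cis to H5 and trans to the C5 side chain, as the target requires.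

Step 8
Reactants: 15 (1S,2S,3S,6R)-3-ethenyl-2-[(1R)-1-hydroxyprop-2-en-1-yl]-3,6-dimethyl-6-(triethylsilyloxy)cycloheptan-1-ol
Product: 16 (3R,3aS,4S,6R,8aS)-6,8a-dimethyl-6-(triethylsilyloxy)-3,3a,4,5,6,7,8,8a-octahydroazulene-3,4-diol
Conditions: second-generation Grubbs catalyst (H2IMes)(PCy3)Cl2Ru=CHPh (5 mol%), CH2Cl2 (5 mM), 40 °C
Reagents that add atoms: none
Why: Ring-closing olefin metathesis between the C1 vinyl group and the allylic-alcohol vinyl group closes the cyclopentene (C2=C3) with loss of ethylene, the trans ring fusion being already fixed at C1 and C5 and readily accommodated by the flexible seven-membered ring.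

Step 9
Reactants: 16 (3R,3aS,4S,6R,8aS)-6,8a-dimethyl-6-(triethylsilyloxy)-3,3a,4,5,6,7,8,8a-octahydroazulene-3,4-diol
Product: 17 (3aS,4S,6R,8aS)-4-hydroxy-6,8a-dimethyl-6-(triethylsilyloxy)-3a,4,5,6,7,8-hexahydroazulen-3(8aH)-one
Conditions: activated MnO2 (excess), CH2Cl2, rt
Reagents that add atoms: none
Why: Chemoselective allylic oxidation by MnO2 converts only the allylic C4 carbinol to the enone, leaves the saturated C6 alcohol untouched, and is neutral enough to spare the epimerisable fusion centre C5.

Step 10
Reactants: 17 (3aS,4S,6R,8aS)-4-hydroxy-6,8a-dimethyl-6-(triethylsilyloxy)-3a,4,5,6,7,8-hexahydroazulen-3(8aH)-one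
Product: 18 (3S,3aS,4S,6R,8aS)-6,8a-dimethyl-3-(propan-2-yl)-6-(triethylsilyloxy)-3,3a,4,5,6,7,8,8a-octahydroazulene-3,4-diol
Conditions: iPrMgCl, anhydrous CeCl3 (4 equiv each), THF, −78 → −40 °C; aq. NH4Cl
Reagents that add atoms: isopropylmagnesium chloride, CC(C)[Mg]Cl
Why: Organocerium 1,2-addition suppresses enolisation and conjugate addition, and after deprotonation of the C6 hydroxyl the isopropyl group is expected to reach the carbonyl from the face carrying H5 and the C6 alkoxide, opposite the angular C1 methyl, so that the C4 hydroxyl ends up cis to that methyl.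

Step 11
Reactants: 19 vanillic acid
Product: 21 4-(tert-butyldimethylsilyloxy)-3-methoxybenzoic acid, via bis-silylated vanillate 20 (not isolated)
Conditions: TBSCl (2.5 equiv), imidazole, DMF, rt; then AcOH–THF–H2O, rt
Reagents that add atoms: tert-butylchlorodimethylsilane, CC(C)(C)[Si](C)(C)Cl
Why: Exhaustive silylation followed by selective hydrolysis of the labile silyl ester (standard phenol protection) leaves the phenol masked so that the acid can be activated without self-acylation.

Step 12
Reactants: 18 (3S,3aS,4S,6R,8aS)-6,8a-dimethyl-3-(propan-2-yl)-6-(triethylsilyloxy)-3,3a,4,5,6,7,8,8a-octahydroazulene-3,4-diol; 21 4-(tert-butyldimethylsilyloxy)-3-methoxybenzoic acid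
Product: 22 (3S,3aS,4S,6R,8aS)-3-hydroxy-6,8a-dimethyl-3-(propan-2-yl)-6-(triethylsilyloxy)-3,3a,4,5,6,7,8,8a-octahydroazulen-4-yl 4-(tert-butyldimethylsilyloxy)-3-methoxybenzoate
Conditions: EDC·HCl, DMAP, CH2Cl2, rt
Reagents that add atoms: none
Why: Steglich esterification acylates the only secondary hydroxyl (C6), since the tertiary C4 hydroxyl and the tertiary C8 silyl ether cannot compete, and no stereocentre is touched.

Step 13
Reactants: 22 (3S,3aS,4S,6R,8aS)-3-hydroxy-6,8a-dimethyl-3-(propan-2-yl)-6-(triethylsilyloxy)-3,3a,4,5,6,7,8,8a-octahydroazulen-4-yl 4-(tert-butyldimethylsilyloxy)-3-methoxybenzoate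
Product: 23 (3S,3aS,4S,6R,8aS)-3,6-dihydroxy-6,8a-dimethyl-3-(propan-2-yl)-3,3a,4,5,6,7,8,8a-octahydroazulen-4-yl 4-hydroxy-3-methoxybenzoate (CNP0113302.1)
Conditions: TBAF (3 equiv), THF, 0 °C → rt
Reagents that add atoms: none
Why: Fluoride-mediated desilylation removes the aryl TBS ether and the tertiary TES ether in one operation, and the benzoate ester and the tertiary allylic alcohol should tolerate the mildly basic medium.

**Compound list**

1 | 2,5-dimethylfuran | Cc1ccc(C)o1 | starting material
2 | 1,1,3,3-tetrabromopropan-2-one (tetrabromoacetone) | BrC(Br)C(=O)C(Br)Br | starting material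
3 | 2,4-dibromo-1,5-dimethyl-8-oxabicyclo[3.2.1]oct-6-en-3-one (cis bridgeheads, mixture at the two CHBr centres; not isolated) | C[C@]12C=C[C@@](C)(O2)C(Br)C(=O)C1Br | intermediate
4 | meso-(1R,5S)-1,5-dimethyl-8-oxabicyclo[3.2.1]oct-6-en-3-one | C[C@]12C=C[C@](C)(CC(=O)C1)O2 | intermediate
5 | meso-(1R,5S)-1,5-dimethyl-8-oxabicyclo[3.2.1]octan-3-one | C[C@]12CC[C@](C)(CC(=O)C1)O2 | intermediate
6 | lithium (1S,5R)-1,5-dimethyl-8-oxabicyclo[3.2.1]oct-2-en-3-olate (not isolated) | C[C@]12CC[C@](C)(CC(O[Li])=C1)O2 | intermediate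
7 | (1S,5R)-1,5-dimethyl-3-(triethylsilyloxy)-8-oxabicyclo[3.2.1]oct-2-ene | C[C@]12CC[C@](C)(CC(O[Si](CC)(CC)CC)=C1)O2 | intermediate
8 | (6R)-3,6-dimethyl-6-(triethylsilyloxy)cyclohept-2-en-1-one | O=C1C=C(C)CC[C@@](C)(O[Si](CC)(CC)CC)C1 | intermediate
9 | (3S,6R)-3-ethenyl-3,6-dimethyl-6-(triethylsilyloxy)-1-(trimethylsilyloxy)cyclohept-1-ene (vinyl trans to OSiEt3) | C[Si](C)(C)OC1=C[C@](C)(C=C)CC[C@@](C)(O[Si](CC)(CC)CC)C1 | intermediate
10 | acrolein (prop-2-enal) | C=CC=O | starting material
11 | lithium (3S,6R)-3-ethenyl-3,6-dimethyl-6-(triethylsilyloxy)cyclohept-1-en-1-olate (not isolated) | [Li]OC1=C[C@](C)(C=C)CC[C@@](C)(O[Si](CC)(CC)CC)C1 | intermediate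
12 | (3S,6R)-1-(dicyclohexylboranyloxy)-3-ethenyl-3,6-dimethyl-6-(triethylsilyloxy)cyclohept-1-ene (not isolated) | C1CCCCC1B(C2CCCCC2)OC3=C[C@](C)(C=C)CC[C@@](C)(O[Si](CC)(CC)CC)C3 | intermediate
13 | (2R,3S,6R)-3-ethenyl-2-[(1R)-1-hydroxyprop-2-en-1-yl]-3,6-dimethyl-6-(triethylsilyloxy)cycloheptan-1-one (anti aldol, side chain trans to vinyl) | O=C1C[C@](C)(O[Si](CC)(CC)CC)CC[C@@](C)(C=C)[C@@H]1[C@H](O)C=C | intermediate
14 | (2R,3S,6R)-2-[(1R)-1-(diethylboranyloxy)prop-2-en-1-yl]-3-ethenyl-3,6-dimethyl-6-(triethylsilyloxy)cycloheptan-1-one, boron chelated to the ketone (not isolated) | O=C1C[C@](C)(O[Si](CC)(CC)CC)CC[C@@](C)(C=C)[C@@H]1[C@H](OB(CC)CC)C=C | intermediate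
15 | (1S,2S,3S,6R)-3-ethenyl-2-[(1R)-1-hydroxyprop-2-en-1-yl]-3,6-dimethyl-6-(triethylsilyloxy)cycloheptan-1-ol | O[C@H]1C[C@](C)(O[Si](CC)(CC)CC)CC[C@@](C)(C=C)[C@@H]1[C@H](O)C=C | intermediate
16 | (3R,3aS,4S,6R,8aS)-6,8a-dimethyl-6-(triethylsilyloxy)-3,3a,4,5,6,7,8,8a-octahydroazulene-3,4-diol (trans-fused) | O[C@H]1C[C@](C)(O[Si](CC)(CC)CC)CC[C@@]2(C)C=C[C@@H](O)[C@H]12 | intermediate
17 | (3aS,4S,6R,8aS)-4-hydroxy-6,8a-dimethyl-6-(triethylsilyloxy)-3a,4,5,6,7,8-hexahydroazulen-3(8aH)-one | O[C@H]1C[C@](C)(O[Si](CC)(CC)CC)CC[C@@]2(C)C=CC(=O)[C@H]12 | intermediate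
18 | (3S,3aS,4S,6R,8aS)-6,8a-dimethyl-3-(propan-2-yl)-6-(triethylsilyloxy)-3,3a,4,5,6,7,8,8a-octahydroazulene-3,4-diol | O[C@H]1C[C@](C)(O[Si](CC)(CC)CC)CC[C@@]2(C)C=C[C@@](O)(C(C)C)[C@H]12 | intermediate
19 | vanillic acid (4-hydroxy-3-methoxybenzoic acid) | COc1cc(C(=O)O)ccc1O | starting material
20 | tert-butyldimethylsilyl 4-(tert-butyldimethylsilyloxy)-3-methoxybenzoate (not isolated) | COc1cc(C(=O)O[Si](C)(C)C(C)(C)C)ccc1O[Si](C)(C)C(C)(C)C | intermediate
21 | 4-(tert-butyldimethylsilyloxy)-3-methoxybenzoic acid | COc1cc(C(=O)O)ccc1O[Si](C)(C)C(C)(C)C | intermediate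
22 | (3S,3aS,4S,6R,8aS)-3-hydroxy-6,8a-dimethyl-3-(propan-2-yl)-6-(triethylsilyloxy)-3,3a,4,5,6,7,8,8a-octahydroazulen-4-yl 4-(tert-butyldimethylsilyloxy)-3-methoxybenzoate | COc1cc(C(=O)O[C@H]2C[C@](C)(O[Si](CC)(CC)CC)CC[C@@]3(C)C=C[C@@](O)(C(C)C)[C@H]23)ccc1O[Si](C)(C)C(C)(C)C | intermediate
23 | (3S,3aS,4S,6R,8aS)-3,6-dihydroxy-6,8a-dimethyl-3-(propan-2-yl)-3,3a,4,5,6,7,8,8a-octahydroazulen-4-yl 4-hydroxy-3-methoxybenzoate | COc1cc(C(=O)O[C@H]2C[C@](C)(O)CC[C@@]3(C)C=C[C@@](O)(C(C)C)[C@H]23)ccc1O | target

**Step count and risks**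

Total steps: 13. Longest linear sequence: 12 (steps 1–10, 12, 13); step 11 is a one-step side branch.

Steps most likely to fail:

1. Step 5. The process at risk is facial selection at C1: the only bias is the remote C8 centre acting through ring conformation, so the vinyl group may enter on both faces. The fallback sets out from 8 and replaces substrate control by catalyst control. It uses a copper-catalysed enantioselective conjugate addition of dimethyl(vinyl)aluminium (from vinylMgBr and Me2AlCl) under a chiral N-heterocyclic carbene or phosphinamine ligand, the ligand enantiomer being the one matched to the substrate. The resulting dimethylaluminium enolate F1 is silylated in the same flask with TMSOTf and rejoins the route at 9.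

2. Step 6. The processes at risk are facial selection at C5 (methyl and vinyl on C1 differ little in size), leakage between anti and syn aldol, and loss of enolate regiochemistry during the lithium-to-boron exchange. The fallback sets out from 9 and uses it directly as the nucleophile in a catalytic enantioselective Mukaiyama aldol reaction with acrolein (SiCl4 activated by a chiral bisphosphoramide Lewis base). This open-transition-state process is anti-selective for cyclic enol silanes, so the catalyst chooses the aldehyde face and, through the anti relationship, the configuration at C5. It comes back to the route at 13 and makes no new compound (F0).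

3. Step 10. The processes at risk are enolisation at the ring-fusion carbon C5, reduction of the ketone by β-hydride transfer from the secondary alkyl reagent, and retro-aldol opening of the β-alkoxy ketone. The fallback sets out from 17 and adds the sp2 nucleophile isopropenylmagnesium bromide with CeCl3, which cannot deliver a β-hydride and is less basic, to give the isopropenyl carbinol F2. The 1,1-disubstituted alkene is then saturated selectively with H2 and RhCl(PPh3)3; the ring alkene, flanked by two fully substituted carbons, should be left untouched. This arrives at 18.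

Further compounds

F1 | step 5 | dimethylaluminium (3S,6R)-3-ethenyl-3,6-dimethyl-6-(triethylsilyloxy)cyclohept-1-en-1-olate | C[Al](C)OC1=C[C@](C)(C=C)CC[C@@](C)(O[Si](CC)(CC)CC)C1
F0 | step 6 | none | none
F2 | step 10 | (3S,3aS,4S,6R,8aS)-6,8a-dimethyl-3-(prop-1-en-2-yl)-6-(triethylsilyloxy)-3,3a,4,5,6,7,8,8a-octahydroazulene-3,4-diol | O[C@H]1C[C@](C)(O[Si](CC)(CC)CC)CC[C@@]2(C)C=C[C@@](O)(C(C)=C)[C@H]12
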